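**Retrosynthetic overview** (chain numbered C1 = ethyl CH3 to C13 = carbon on the pyrone)
1. Cut C6–C7 (acyl–alkenyl bond of the cross-conjugated dienone) last: a pyrone-bearing C7 alkenyl iodide plus the 2-pyridyl thioester of (2E,4S)-2,4-dimethylhex-2-enoic acid, joined by a nickel-catalysed electroreductive coupling at a sacrificial zinc anode.
2. Thioester (C1–C6, C3 stereocentre): from (S)-2-methylbutan-1-ol by one-flask oxidation–Wittig, saponification and thioesterification.
3. Alkenyl iodide (C7–C13): C12=C13 by aldol/dehydration of the 6-ethyl-4-hydroxy-3,5-dimethyl-2-pyrone dianion with an iodo-dienal; C10=C11 by Wittig; C7–I by hydrozirconation–iodination of a 2-alkyne made from the (S)-Roche ester (C9 stereocentre).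
4. Only ring: the α-pyrone, formed first from ethyl 2-methyl-3-oxopentanoate (dianion acylation, lactonisation) and carried on with its 4-OH free.

Assumption: operations run in one flask, or on crude material without purification, count as one step; compounds passed on this way are marked "not isolated".

**Step 1**
Reactants: 1 (S)-2-methylbutan-1-ol
Product: 3 ethyl (2E,4S)-2,4-dimethylhex-2-enoate, via aldehyde 2 (not isolated)
Conditions: TEMPO (10 mol%), PhI(OAc)2 (1.1 equiv), CH2Cl2, rt; then Ph3P=C(Me)CO2Et (1.5 equiv), 40 °C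
Reagents that add atoms: ethyl 2-(triphenylphosphoranylidene)propanoate, CCOC(=O)C(C)=P(c1ccccc1)(c1ccccc1)c1ccccc1
Why: Oxoammonium oxidation gives the volatile, epimerisable aldehyde 2, which is trapped in the same flask by Wittig olefination with the stabilised ylide to give the E-trisubstituted enoate; the C3 stereocentre comes unchanged from 1 because no base is present.

**Step 2**
Reactants: 3 ethyl (2E,4S)-2,4-dimethylhex-2-enoate
Product: 4 (2E,4S)-2,4-dimethylhex-2-enoic acid
Conditions: LiOH (3 equiv), THF/MeOH/H2O, 45 °C; then 1 M HCl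
Reagents that add atoms: lithium hydroxide, [Li+].[OH-]
Why: Plain ester saponification; the γ-stereocentre and the E-alkene are not affected by aqueous hydroxide.

**Step 3**
Reactants: 4 (2E,4S)-2,4-dimethylhex-2-enoic acid
Product: 5 S-(pyridin-2-yl) (2E,4S)-2,4-dimethylhex-2-enethioate
Conditions: 2,2'-dipyridyl disulfide (1.2 equiv), PPh3 (1.2 equiv), MeCN, rt
Reagents that add atoms: 2,2'-dipyridyl disulfide, c1ccc(SSc2ccccn2)nc1
Why: Mukaiyama redox condensation gives the 2-pyridyl thioester under neutral conditions, an acyl donor that chelates nickel but is too weak to acylate a pyronate.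

**Step 4**
Reactants: 6 methyl (S)-3-hydroxy-2-methylpropanoate
Product: 7 methyl (S)-3-[(tert-butyldimethylsilyl)oxy]-2-methylpropanoate
Conditions: TBSCl (1.1 equiv), imidazole (1.5 equiv), CH2Cl2, 0 °C to rt
Reagents that add atoms: tert-butyldimethylsilyl chloride, CC(C)(C)[Si](C)(C)Cl
Why: Standard silylation of the primary alcohol; the stereocentre (future C9) is bought in 6.

**Step 5**
Reactants: 7 methyl (S)-3-[(tert-butyldimethylsilyl)oxy]-2-methylpropanoate
Product: 9 (R)-tert-butyldimethyl[(2-methylbut-3-yn-1-yl)oxy]silane, via aldehyde 8 (not isolated)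
Conditions: i-Bu2AlH (1.1 equiv), CH2Cl2, −78 °C; then MeOH, K2CO3 (3 equiv), dimethyl (1-diazo-2-oxopropyl)phosphonate (1.4 equiv), −78 to 0 °C
Reagents that add atoms: dimethyl (1-diazo-2-oxopropyl)phosphonate, CC(=O)C(=[N+]=[N-])P(=O)(OC)OC
Why: Partial reduction to aldehyde 8 followed in the same flask by Seyferth–Gilbert homologation with the Ohira–Bestmann reagent gives the terminal alkyne; keeping 8 cold and unisolated preserves the α-stereocentre (the descriptor changes from S to R only through CIP priorities).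

**Step 6**
Reactants: 9 (R)-tert-butyldimethyl[(2-methylbut-3-yn-1-yl)oxy]silane
Product: 10 (R)-tert-butyldimethyl[(2-methylpent-3-yn-1-yl)oxy]silane
Conditions: n-BuLi (1.1 equiv), THF, −78 °C; MeI (2 equiv), −78 °C to rt
Reagents that add atoms: iodomethane, CI
Why: Acetylide alkylation; the propargylic C–H is far less acidic than the alkyne C–H, so the stereocentre is untouched.

**Step 7**
Reactants: 10 (R)-tert-butyldimethyl[(2-methylpent-3-yn-1-yl)oxy]silane
Product: 13 (2R,3E)-4-iodo-2-methylpent-3-en-1-ol, via alkenylzirconocene 11 (not isolated), via silyl ether 12 (not isolated)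
Conditions: Cp2Zr(H)Cl (2.5 equiv), THF, 50 °C; I2, −20 °C; aq. Na2S2O3; crude in MeOH, camphorsulfonic acid (10 mol%), rt
Reagents that add atoms: iodine, [I][I]; Cp2Zr(H)Cl, [H][Zr](Cl)(C1C=CC=C1)C1C=CC=C1 (zirconium fragment carried by 11 only)
Why: Syn-hydrozirconation with excess reagent equilibrates zirconium to the less hindered alkyne carbon (next to CH3), iodinolysis with retention gives the E-alkenyl iodide, and acid methanolysis removes the silyl group; the stereocentre is not involved.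

**Step 8**
Reactants: 13 (2R,3E)-4-iodo-2-methylpent-3-en-1-ol
Product: 15 (2E,4S,5E)-6-iodo-2,4-dimethylhepta-2,5-dienal, via aldehyde 14 (not isolated)
Conditions: Dess–Martin periodinane (1.3 equiv), NaHCO3, CH2Cl2, 0 °C; filter, concentrate cold; Ph3P=C(Me)CHO (2 equiv), toluene, 80 °C
Reagents that add atoms: 2-(triphenylphosphoranylidene)propanal, CC(C=O)=P(c1ccccc1)(c1ccccc1)c1ccccc1
Why: Buffered Dess–Martin oxidation and immediate Wittig olefination with the neutral formyl-stabilised ylide give the E-enal; the α-chiral β,γ-unsaturated aldehyde 14 never meets base, so C9 is retained (descriptor becomes S by CIP priorities only).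

**Step 9**
Reactants: 16 ethyl 2-methyl-3-oxopentanoate
Product: 18 6-ethyl-4-hydroxy-3,5-dimethyl-2H-pyran-2-one, via triketoester 17 (not isolated)
Conditions: NaH (1.1 equiv), THF, 0 °C; n-BuLi (1.05 equiv), 0 °C; EtC(O)N(OMe)Me (1.0 equiv), −78 to 0 °C; 1 M HCl; crude, DBU, toluene, 80 °C
Reagents that add atoms: N-methoxy-N-methylpropanamide, CCC(=O)N(C)OC
Why: Weiler dianion γ-acylation with a Weinreb amide gives the 3,5-diketoester, whose enol oxygen lactonises onto the ester (DBU) to form the 4-hydroxy-2-pyrone ring; no stereocentre survives in 18.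

**Step 10**
Reactants: 18 6-ethyl-4-hydroxy-3,5-dimethyl-2H-pyran-2-one, 15 (2E,4S,5E)-6-iodo-2,4-dimethylhepta-2,5-dienal
Product: 19 4-hydroxy-6-[(4E,6S,7E)-3-hydroxy-8-iodo-4,6-dimethylnona-4,7-dien-2-yl]-3,5-dimethyl-2H-pyran-2-one
Conditions: 18 (1.3 equiv), LiN(i-Pr)2 (2.7 equiv), THF, −78 to −40 °C; 15, −78 °C; AcOH quench at −78 °C
Reagents that add atoms: none
Why: The O,C-dilithio dianion of the hydroxypyrone undergoes aldol 1,2-addition to the enal faster than γ-deprotonation at −78 °C, and the alkenyl iodide is inert to amide base; the two new centres form unselectively and are removed in step 11, while C9 is untouched.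

**Step 11**
Reactants: 19 4-hydroxy-6-[(4E,6S,7E)-3-hydroxy-8-iodo-4,6-dimethylnona-4,7-dien-2-yl]-3,5-dimethyl-2H-pyran-2-one
Product: 22 4-hydroxy-6-[(2E,4E,6S,7E)-8-iodo-4,6-dimethylnona-2,4,7-trien-2-yl]-3,5-dimethyl-2H-pyran-2-one, via bis-mesylate 20 (not isolated), via pyrone mesylate 21 (not isolated)
Conditions: MsCl (3 equiv), Et3N (5 equiv), CH2Cl2, 0 °C; DBU (4 equiv), rt; then 1 M aq. LiOH, THF, rt; 1 M HCl to pH 3
Reagents that add atoms: methanesulfonyl chloride, CS(=O)(=O)Cl (mesyl groups carried by 20 and 21 only)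
Why: Mesylating both hydroxyls makes the pyrone neutral, so DBU removes the pyrone-activated C13–H and E1cB elimination converges all aldol diastereomers on the conjugated (E)-diene; hydroxide then cleaves the vinylogous-acid mesylate at sulfur to return the 4-OH, and C9–H is too weakly acidic for either base.

**Step 12**
Reactants: 22 4-hydroxy-6-[(2E,4E,6S,7E)-8-iodo-4,6-dimethylnona-2,4,7-trien-2-yl]-3,5-dimethyl-2H-pyran-2-one, 5 S-(pyridin-2-yl) (2E,4S)-2,4-dimethylhex-2-enethioate
Product: 25 4-hydroxy-3,5-dimethyl-6-[(2E,4E,6S,7E,10E,12S)-4,6,8,10,12-pentamethyl-9-oxotetradeca-2,4,7,10-tetraen-2-yl]-2H-pyran-2-one, via silyl ether 23 (not isolated), via silylated ketone 24 (not isolated)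
Conditions: BSA (1.2 equiv), DMA, rt; then 5 (1.5 equiv), NiBr2(dme) (10 mol%), 4,4'-di-tert-butyl-2,2'-bipyridine (12 mol%), LiBr (0.2 M), Zn anode, Ni-foam cathode, undivided cell, 3 mA, 2.5 F/mol, rt; 10% aq. citric acid work-up
Reagents that add atoms: N,O-bis(trimethylsilyl)acetamide, CC(=N[Si](C)(C)C)O[Si](C)(C)C (its Me3Si group is carried by 23 and 24 only)
Why: Proposed new method: a nickel-catalysed electroreductive acyl–alkenyl cross-electrophile coupling in which cathodically formed zerovalent nickel inserts into the alkenyl C–I bond of 23 with retention of E geometry, one-electron reduction gives an alkenyl monovalent nickel species that adds oxidatively to the N-chelating acyl C–S bond of 5, and the acyl(alkenyl) trivalent nickel reductively eliminates the C6–C7 dienone while zinc ions from the anode take up iodide and pyridinethiolate; in situ silylation removes the acidic pyrone proton (no protodeiodination), and no radical or base reaches C3 or C9, so both stereocentres are retained; the closest known reactions are the nickel-catalysed reductive ketone synthesis from 2-pyridyl thioesters and alkyl halides with zinc powder and nickel-electrocatalytic reductive couplings of alkenyl halides, neither shown for an alkenyl iodide with an α,β-unsaturated thioester to give a divinyl ketone.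

**Compound list**
1 | (S)-2-methylbutan-1-ol | CC[C@H](C)CO | starting material
2 | (S)-2-methylbutanal | CC[C@H](C)C=O | intermediate
3 | ethyl (2E,4S)-2,4-dimethylhex-2-enoate | CC[C@H](C)/C=C(\C)C(=O)OCC | intermediate
4 | (2E,4S)-2,4-dimethylhex-2-enoic acid | CC[C@H](C)/C=C(\C)C(=O)O | intermediate
5 | S-(pyridin-2-yl) (2E,4S)-2,4-dimethylhex-2-enethioate | CC[C@H](C)/C=C(\C)C(=O)Sc1ccccn1 | intermediate
6 | methyl (S)-3-hydroxy-2-methylpropanoate | COC(=O)[C@@H](C)CO | starting material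
7 | methyl (S)-3-[(tert-butyldimethylsilyl)oxy]-2-methylpropanoate | COC(=O)[C@@H](C)CO[Si](C)(C)C(C)(C)C | intermediate
8 | (S)-3-[(tert-butyldimethylsilyl)oxy]-2-methylpropanal | O=C[C@@H](C)CO[Si](C)(C)C(C)(C)C | intermediate
9 | (R)-tert-butyldimethyl[(2-methylbut-3-yn-1-yl)oxy]silane | C#C[C@@H](C)CO[Si](C)(C)C(C)(C)C | intermediate
10 | (R)-tert-butyldimethyl[(2-methylpent-3-yn-1-yl)oxy]silane | CC#C[C@@H](C)CO[Si](C)(C)C(C)(C)C | intermediate
11 | chlorobis(cyclopentadienyl)[(2E,4R)-5-[(tert-butyldimethylsilyl)oxy]-4-methylpent-2-en-2-yl]zirconium | Cl[Zr](C1C=CC=C1)(C1C=CC=C1)/C(C)=C/[C@@H](C)CO[Si](C)(C)C(C)(C)C | intermediate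
12 | tert-butyl{[(2R,3E)-4-iodo-2-methylpent-3-en-1-yl]oxy}dimethylsilane | I/C(C)=C/[C@@H](C)CO[Si](C)(C)C(C)(C)C | intermediate
13 | (2R,3E)-4-iodo-2-methylpent-3-en-1-ol | I/C(C)=C/[C@@H](C)CO | intermediate
14 | (2R,3E)-4-iodo-2-methylpent-3-enal | I/C(C)=C/[C@@H](C)C=O | intermediate
15 | (2E,4S,5E)-6-iodo-2,4-dimethylhepta-2,5-dienal | I/C(C)=C/[C@@H](C)/C=C(C)/C=O | intermediate
16 | ethyl 2-methyl-3-oxopentanoate (racemic) | CCC(=O)C(C)C(=O)OCC | starting material
17 | ethyl 2,4-dimethyl-3,5-dioxoheptanoate (stereoisomer mixture) | CCC(=O)C(C)C(=O)C(C)C(=O)OCC | intermediate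
18 | 6-ethyl-4-hydroxy-3,5-dimethyl-2H-pyran-2-one | CCc1oc(=O)c(C)c(O)c1C | intermediate
19 | 4-hydroxy-6-[(4E,6S,7E)-3-hydroxy-8-iodo-4,6-dimethylnona-4,7-dien-2-yl]-3,5-dimethyl-2H-pyran-2-one (mixture at the two new centres) | I/C(C)=C/[C@@H](C)/C=C(C)/C(O)C(C)c1oc(=O)c(C)c(O)c1C | intermediate
20 | (4E,6S,7E)-2-[3,5-dimethyl-4-(methylsulfonyloxy)-2-oxo-2H-pyran-6-yl]-8-iodo-4,6-dimethylnona-4,7-dien-3-yl methanesulfonate | I/C(C)=C/[C@@H](C)/C=C(C)/C(OS(C)(=O)=O)C(C)c1oc(=O)c(C)c(OS(C)(=O)=O)c1C | intermediate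
21 | 6-[(2E,4E,6S,7E)-8-iodo-4,6-dimethylnona-2,4,7-trien-2-yl]-3,5-dimethyl-2-oxo-2H-pyran-4-yl methanesulfonate | I/C(C)=C/[C@@H](C)/C=C(C)/C=C(\C)c1oc(=O)c(C)c(OS(C)(=O)=O)c1C | intermediate
22 | 4-hydroxy-6-[(2E,4E,6S,7E)-8-iodo-4,6-dimethylnona-2,4,7-trien-2-yl]-3,5-dimethyl-2H-pyran-2-one | I/C(C)=C/[C@@H](C)/C=C(C)/C=C(\C)c1oc(=O)c(C)c(O)c1C | intermediate
23 | 6-[(2E,4E,6S,7E)-8-iodo-4,6-dimethylnona-2,4,7-trien-2-yl]-3,5-dimethyl-4-[(trimethylsilyl)oxy]-2H-pyran-2-one | I/C(C)=C/[C@@H](C)/C=C(C)/C=C(\C)c1oc(=O)c(C)c(O[Si](C)(C)C)c1C | intermediate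
24 | 3,5-dimethyl-6-[(2E,4E,6S,7E,10E,12S)-4,6,8,10,12-pentamethyl-9-oxotetradeca-2,4,7,10-tetraen-2-yl]-4-[(trimethylsilyl)oxy]-2H-pyran-2-one | CC[C@H](C)/C=C(\C)C(=O)/C(C)=C/[C@@H](C)/C=C(C)/C=C(\C)c1oc(=O)c(C)c(O[Si](C)(C)C)c1C | intermediate
25 | 4-hydroxy-3,5-dimethyl-6-[(2E,4E,6S,7E,10E,12S)-4,6,8,10,12-pentamethyl-9-oxotetradeca-2,4,7,10-tetraen-2-yl]-2H-pyran-2-one | CC[C@H](C)/C=C(\C)C(=O)/C(C)=C/[C@@H](C)/C=C(C)/C=C(\C)c1oc(=O)c(C)c(O)c1C | target

**Totals**
Total step count: 12. Longest linear sequence: 8 steps (6 to 25 through steps 4, 5, 6, 7, 8, 10, 11 and 12).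

**Three steps most likely to fail**

Step 12 (the new electroreductive acyl–alkenyl coupling; risks are alkenyl homocoupling, protodeiodination and over-reduction of the dienone). The fallback uses known chemistry, sets out from 22 and comes back at 25. Alcohol 1 is taken through the oxidation–Wittig sequence of step 1 with 2-(triphenylphosphoranylidene)propanal in place of the ester ylide to give (2E,4S)-2,4-dimethylhex-2-enal F1. Iodide 22, masked in the flask as silyl ether 23 as in step 12, is added to F1 under Nozaki–Hiyama–Kishi conditions (CrCl2 4 equiv, NiCl2 1 mol%, DMF/THF, rt). This gives the silyl-protected carbinol 6-[(2E,4E,6S,7E,10E,12S)-9-hydroxy-4,6,8,10,12-pentamethyltetradeca-2,4,7,10-tetraen-2-yl]-3,5-dimethyl-4-[(trimethylsilyl)oxy]-2H-pyran-2-one F2, which is not isolated. Acidic work-up desilylates it to 4-hydroxy-6-[(2E,4E,6S,7E,10E,12S)-9-hydroxy-4,6,8,10,12-pentamethyltetradeca-2,4,7,10-tetraen-2-yl]-3,5-dimethyl-2H-pyran-2-one F3 (both carbinol epimers). Dess–Martin periodinane (NaHCO3, CH2Cl2, 0 °C) oxidises F3 to 25.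

Step 8 (the α-chiral β,γ-unsaturated aldehyde 14 may epimerise or move into conjugation while heated with the sluggish formyl ylide). The fallback sets out from 13 and comes back at 15. Alcohol 13 is oxidised as in step 8 and crude 14 is treated at room temperature with the more reactive ethyl 2-(triphenylphosphoranylidene)propanoate in CH2Cl2 to give ethyl (2E,4S,5E)-6-iodo-2,4-dimethylhepta-2,5-dienoate F4. i-Bu2AlH (2.2 equiv, CH2Cl2, −78 °C) reduces F4 to (2E,4S,5E)-6-iodo-2,4-dimethylhepta-2,5-dien-1-ol F5, and MnO2 (CH2Cl2, rt) oxidises F5 to 15.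

Step 11 (the dehydration needs both hydroxyls mesylated, E-selective E1cB elimination and clean removal of the pyrone mesylate). The fallback builds the pyrone last, sets out from 15 and comes back at 22, bypassing 19 to 21. Wittig reaction of 15 with 2-(triphenylphosphoranylidene)propanal (toluene, 90 °C) gives (2E,4E,6S,7E)-8-iodo-2,4,6-trimethylnona-2,4,7-trienal F6. The NaH/n-BuLi dianion of 16 adds to F6 at −78 °C to give ethyl (6E,8E,10S,11E)-5-hydroxy-12-iodo-2,4,6,8,10-pentamethyl-3-oxotrideca-6,8,11-trienoate F7. Dess–Martin oxidation gives ethyl (6E,8E,10S,11E)-12-iodo-2,4,6,8,10-pentamethyl-3,5-dioxotrideca-6,8,11-trienoate F8, and DBU in toluene lactonises F8 to 22.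

**Further compounds**
F1 | step 12 | (2E,4S)-2,4-dimethylhex-2-enal | CC[C@H](C)/C=C(\C)C=O
F2 | step 12 | 6-[(2E,4E,6S,7E,10E,12S)-9-hydroxy-4,6,8,10,12-pentamethyltetradeca-2,4,7,10-tetraen-2-yl]-3,5-dimethyl-4-[(trimethylsilyl)oxy]-2H-pyran-2-one | CC[C@H](C)/C=C(\C)C(O)/C(C)=C/[C@@H](C)/C=C(C)/C=C(\C)c1oc(=O)c(C)c(O[Si](C)(C)C)c1C
F3 | step 12 | 4-hydroxy-6-[(2E,4E,6S,7E,10E,12S)-9-hydroxy-4,6,8,10,12-pentamethyltetradeca-2,4,7,10-tetraen-2-yl]-3,5-dimethyl-2H-pyran-2-one | CC[C@H](C)/C=C(\C)C(O)/C(C)=C/[C@@H](C)/C=C(C)/C=C(\C)c1oc(=O)c(C)c(O)c1C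
F4 | step 8 | ethyl (2E,4S,5E)-6-iodo-2,4-dimethylhepta-2,5-dienoate | I/C(C)=C/[C@@H](C)/C=C(\C)C(=O)OCC
F5 | step 8 | (2E,4S,5E)-6-iodo-2,4-dimethylhepta-2,5-dien-1-ol | I/C(C)=C/[C@@H](C)/C=C(\C)CO
F6 | step 11 | (2E,4E,6S,7E)-8-iodo-2,4,6-trimethylnona-2,4,7-trienal | I/C(C)=C/[C@@H](C)/C=C(C)/C=C(\C)C=O
F7 | step 11 | ethyl (6E,8E,10S,11E)-5-hydroxy-12-iodo-2,4,6,8,10-pentamethyl-3-oxotrideca-6,8,11-trienoate | I/C(C)=C/[C@@H](C)/C=C(C)/C=C(\C)C(O)C(C)C(=O)C(C)C(=O)OCC
F8 | step 11 | ethyl (6E,8E,10S,11E)-12-iodo-2,4,6,8,10-pentamethyl-3,5-dioxotrideca-6,8,11-trienoate | I/C(C)=C/[C@@H](C)/C=C(C)/C=C(\C)C(=O)C(C)C(=O)C(C)C(=O)OCC
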